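## Retrosynthetic overview
1. The heterocyclic C-ring is not pre-built. In the last flask the methylcyclohexene is made by an exo, VANOL-borate-templated [4+2]. The dihydropyranone is then made by 6-endo phenoxide opening of an (αR,βS)-epoxy ketone carried on the diene partner.
2. The dienyl epoxychalcone comes from Juliá–Colonna epoxidation of a chalcone. That chalcone is built from 2,4-bis(allyloxy)acetophenone and O-allyl-5-dienylsalicylaldehyde, and the diene comes from Heck arylation of isoprene with 5-bromosalicylaldehyde.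
3. The chromeno-2'-hydroxychalcone comes from Claisen–Schmidt condensation of 2,4-bis(allyloxy)benzaldehyde with an acetylchromenol. The acetylchromenol is made from resacetophenone and prenal (aldol/oxa-6π).
4. Ring order: 2H-pyran (chromene), then oxirane (stereo-relay, consumed), then cyclohexene and dihydropyranone together. Allyl is the only protecting group.

Assumption: poly-L-leucine is taken to give the (αR,βS)-epoxy ketone; this is verified on the first run and the equally available antipodal catalyst is used if the sense is opposite. Both VANOL enantiomers are available, and the one whose borate leaves the Cα-Si face of the chelated chalcone open is to be established on the first run.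

## Route

Step 1
Reactants: 1 2,4-dihydroxyacetophenone; 2 3-methylbut-2-enal (prenal)
Product: 3 1-(5-hydroxy-2,2-dimethyl-2H-chromen-6-yl)ethan-1-one
Conditions: pyridine, 140 °C (sealed tube), 18 h
Reagents that add atoms: none
Why: Aldol-type attack of resorcinol C-3 (between the two oxygens, the chelated 2-OH staying free) on prenal, dehydration to an o-quinone methide and oxa-6π electrocyclisation (formal [3+3] chromenylation) give the angular 5-hydroxy-6-acylchromene; no stereocentre.

Step 2
Reactants: 4 2,4-dihydroxybenzaldehyde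
Product: 5 2,4-bis(allyloxy)benzaldehyde
Conditions: allyl bromide, K2CO3, DMF, 60 °C
Reagents that add atoms: allyl bromide, C=CCBr
Why: Double Williamson etherification gives a base-stable group that is later removed under near-neutral Pd(0) conditions.

Step 3
Reactants: 3 acetylchromenol; 5 2,4-bis(allyloxy)benzaldehyde
Product: 6 (E)-3-[2,4-bis(allyloxy)phenyl]-1-(5-hydroxy-2,2-dimethyl-2H-chromen-6-yl)prop-2-en-1-one
Conditions: KOH, EtOH–H2O, rt, 48 h; then aq HCl to pH 5
Reagents that add atoms: none
Why: Claisen–Schmidt condensation with E1cB dehydration gives the thermodynamic E-enone and keeps the chelated 2'-OH free as the later boron anchor.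

Step 4
Reactants: 1 2,4-dihydroxyacetophenone
Product: 7 1-[2,4-bis(allyloxy)phenyl]ethan-1-one
Conditions: allyl bromide, K2CO3, DMF, 70 °C
Reagents that add atoms: allyl bromide, C=CCBr
Why: Williamson etherification under forcing conditions also alkylates the hydrogen-bonded 2-OH, so this ketone can never chelate boron later.

Step 5
Reactants: 8 5-bromo-2-hydroxybenzaldehyde; 9 isoprene
Product: 10 2-hydroxy-5-[(1E)-3-methylbuta-1,3-dien-1-yl]benzaldehyde
Conditions: Pd(OAc)2 (3 mol %), P(o-tol)3, Et3N, MeCN, BHT, isoprene (5 equiv), 100 °C (sealed tube)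
Reagents that add atoms: none
Why: In this Mizoroki–Heck arylation of a 1,3-diene, Ar–Pd adds to the unsubstituted vinyl terminus of isoprene and benzylic β-hydride elimination from the π-allyl gives the conjugated E-diene.

Step 6
Reactants: 10 dienyl salicylaldehyde
Product: 11 2-(allyloxy)-5-[(1E)-3-methylbuta-1,3-dien-1-yl]benzaldehyde
Conditions: allyl bromide, K2CO3, DMF, rt
Reagents that add atoms: allyl bromide, C=CCBr
Why: Williamson etherification at room temperature leaves the diene untouched and masks the B-ring phenol, which would otherwise deactivate the enone and attack the later epoxide.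

Step 7
Reactants: 7 2,4-bis(allyloxy)acetophenone; 11 O-allyl dienyl salicylaldehyde
Product: 12 (E)-1-[2,4-bis(allyloxy)phenyl]-3-{2-(allyloxy)-5-[(1E)-3-methylbuta-1,3-dien-1-yl]phenyl}prop-2-en-1-one
Conditions: KOH, EtOH, rt, 24 h
Reagents that add atoms: none
Why: Claisen–Schmidt condensation gives the E-enone, and allyl ethers and the diene are inert to hydroxide at room temperature.

Step 8
Reactants: 12 dienyl chalcone
Product: 13 [2,4-bis(allyloxy)phenyl][(2R,3S)-3-{2-(allyloxy)-5-[(1E)-3-methylbuta-1,3-dien-1-yl]phenyl}oxiran-2-yl]methanone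
Conditions: poly-L-leucine, urea·H2O2, DBU, THF, rt, 24–48 h
Reagents that add atoms: urea–hydrogen peroxide, NC(N)=O.OO
Why: In this Juliá–Colonna (asymmetric Weitz–Scheffer) epoxidation, hydroperoxide attacks only the electron-poor enone C=C (diene and allyl groups are not electrophilic), and the L-leucine helix delivers it to the face giving the trans-(αR,βS)-epoxide, which holds the information for C3 (kept) and C2 (to be inverted).

Step 9
Reactants: 6 chromeno-2'-hydroxychalcone; 13 dienyl epoxychalcone
Product: 17 target CNP0204112.1, via exo cycloadduct penta-O-allyl epoxy ketone 14 (not isolated), via A-ring-unmasked epoxy ketone 15 (not isolated), via tri-O-allyl dihydroflavonol 16 (not isolated)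
Conditions: VANOL (1.1 equiv, enantiomer chosen for 14), B(OPh)3 (1.05 equiv), PhMe, 80 °C, then vacuum; 6 (1.15 equiv), 5 Å MS, PhCF3, rt; 13 (1.0 equiv), rt, 36 h; then THF–MeOH, morpholine (15 equiv), Pd(PPh3)4 (10 mol %), rt, Ar
Reagents that add atoms: none
Why: Proposed new method: covalent chelation of the 2'-OH/C=O of 6 to the chosen VANOL borate makes it the only activated dienophile (no free Lewis acid remains for the epoxide) and leaves its Cα-Si face open, so the p-alkoxystyryl diene of 13 adds with "ortho" regiochemistry through the aroyl-exo transition state (the vaulted ligand crowds the space the diene C2–C3(Me) edge needs in the endo mode) to set the all-trans cyclohexene (C-aryl R, C-aroyl R, C-resorcinyl S), after which Pd(0)/morpholine removes allyl fastest from the acyl-activated A-ring (best phenoxide leaving groups) and its 2'-phenoxide opens the epoxide 6-endo at the benzylic carbon with inversion while Cα–O is untouched, giving the 2R,3R-trans dihydroflavonol before the last three allyl groups are cleaved; the closest known reaction types are the chiral-borate Diels–Alder reaction of 2'-hydroxychalcones, Tsuji–Trost deallylation and the stereospecific cyclisation of 2'-hydroxychalcone epoxides (Algar–Flynn–Oyamada manifold), here run in one flask on an epoxide-bearing diene.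

## Compound list
1 | 2,4-dihydroxyacetophenone | CC(=O)c1ccc(O)cc1O | starting material
2 | 3-methylbut-2-enal | CC(C)=CC=O | starting material
3 | 1-(5-hydroxy-2,2-dimethyl-2H-chromen-6-yl)ethan-1-one | CC(=O)c1ccc2c(c1O)C=CC(C)(C)O2 | intermediate
4 | 2,4-dihydroxybenzaldehyde | O=Cc1ccc(O)cc1O | starting material
5 | 2,4-bis(allyloxy)benzaldehyde | C=CCOc1ccc(C=O)c(OCC=C)c1 | intermediate
6 | (E)-3-[2,4-bis(allyloxy)phenyl]-1-(5-hydroxy-2,2-dimethyl-2H-chromen-6-yl)prop-2-en-1-one | C=CCOc1ccc(/C=C/C(=O)c2ccc3c(c2O)C=CC(C)(C)O3)c(OCC=C)c1 | intermediate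
7 | 1-[2,4-bis(allyloxy)phenyl]ethan-1-one | CC(=O)c1ccc(OCC=C)cc1OCC=C | intermediate
8 | 5-bromo-2-hydroxybenzaldehyde | O=Cc1cc(Br)ccc1O | starting material
9 | isoprene | C=CC(C)=C | starting material
10 | 2-hydroxy-5-[(1E)-3-methylbuta-1,3-dien-1-yl]benzaldehyde | O=Cc1cc(/C=C/C(C)=C)ccc1O | intermediate
11 | 2-(allyloxy)-5-[(1E)-3-methylbuta-1,3-dien-1-yl]benzaldehyde | O=Cc1cc(/C=C/C(C)=C)ccc1OCC=C | intermediate
12 | (E)-1-[2,4-bis(allyloxy)phenyl]-3-{2-(allyloxy)-5-[(1E)-3-methylbuta-1,3-dien-1-yl]phenyl}prop-2-en-1-one | C=CCOc1ccc(C(=O)/C=C/c2cc(/C=C/C(C)=C)ccc2OCC=C)c(OCC=C)c1 | intermediate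
13 | [2,4-bis(allyloxy)phenyl][(2R,3S)-3-{2-(allyloxy)-5-[(1E)-3-methylbuta-1,3-dien-1-yl]phenyl}oxiran-2-yl]methanone (trans, αR,βS) | C=CCOc1ccc(C(=O)[C@@H]2O[C@H]2c2cc(/C=C/C(C)=C)ccc2OCC=C)c(OCC=C)c1 | intermediate
14 | exo (all-trans) cycloadduct: {(1R,2R,6S)-2-{4-(allyloxy)-3-[(2S,3R)-3-(2,4-bis(allyloxy)benzoyl)oxiran-2-yl]phenyl}-6-[2,4-bis(allyloxy)phenyl]-4-methylcyclohex-3-en-1-yl}(5-hydroxy-2,2-dimethyl-2H-chromen-6-yl)methanone | CC1=C[C@@H](c2ccc(OCC=C)c([C@@H]3O[C@H]3C(=O)c3ccc(OCC=C)cc3OCC=C)c2)[C@H](C(=O)c2ccc3c(c2O)C=CC(C)(C)O3)[C@@H](c2ccc(OCC=C)cc2OCC=C)C1 | intermediate (not isolated)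
15 | as 14, but with the benzoyl ring on the oxirane as the free 2,4-dihydroxybenzoyl group (three allyl ethers left) | CC1=C[C@@H](c2ccc(OCC=C)c([C@@H]3O[C@H]3C(=O)c3ccc(O)cc3O)c2)[C@H](C(=O)c2ccc3c(c2O)C=CC(C)(C)O3)[C@@H](c2ccc(OCC=C)cc2OCC=C)C1 | intermediate (not isolated)
16 | (2R,3R)-trans-dihydroflavonol, i.e. the target with its 2'-OH and the two resorcinyl OH still as allyl ethers | CC1=C[C@@H](c2ccc(OCC=C)c([C@H]3Oc4cc(O)ccc4C(=O)[C@@H]3O)c2)[C@H](C(=O)c2ccc3c(c2O)C=CC(C)(C)O3)[C@@H](c2ccc(OCC=C)cc2OCC=C)C1 | intermediate (not isolated)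
17 | (2R,3R)-2-{5-[(1R,5S,6R)-5-(2,4-dihydroxyphenyl)-6-(5-hydroxy-2,2-dimethyl-2H-chromene-6-carbonyl)-3-methylcyclohex-2-en-1-yl]-2-hydroxyphenyl}-3,7-dihydroxychroman-4-one | CC1=C[C@@H](c2ccc(O)c([C@H]3Oc4cc(O)ccc4C(=O)[C@@H]3O)c2)[C@H](C(=O)c2ccc3c(c2O)C=CC(C)(C)O3)[C@@H](c2ccc(O)cc2O)C1 | target

## Count and risks
Total steps: 9. Longest linear sequence: 5 (steps 5, 6, 7, 8, 9).

**Step 9 (most likely to fail).**
- The exo:endo ratio is substrate-dependent for a diene aryl group without ortho substituents.
- The electron-rich aryl epoxide may not survive 36 h next to boron and phenol.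
- If the B-ring phenol is freed early, it can attack Cα (5-exo) instead of the wanted 6-endo closure.

The fallback sets out from 13 and comes back at 17. It uncouples the two ring closures and builds the heterocycle first. Pd(PPh3)4/morpholine on 13 gives, by the same deallylation and 6-endo opening, (2R,3R)-3,7-dihydroxy-2-{2-hydroxy-5-[(1E)-3-methylbuta-1,3-dien-1-yl]phenyl}chroman-4-one F1. Allyl chloroformate/pyridine turns it into the tris(allyl carbonate) of this dienyl dihydroflavonol F2, a diene with neither epoxide nor free OH. The VANOL-borate cycloaddition with 6 (ligand enantiomer as required) then gives the isolable exo adduct bearing two allyl ethers and three allyl carbonates F3, which is freed from the endo isomer by chromatography. One Pd(PPh3)4/morpholine treatment removes all five groups and gives 17.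

**Step 8.** Two ortho-alkoxy groups and two electron-rich rings slow hydroperoxide addition and may erode the ee. The fallback sets out from 11 and comes back at 13. It makes the oxirane by iminium catalysis on an enal instead of by peroxide addition to the hindered diaryl enone.
- Wittig homologation of 11 with Ph3P=CHCHO (PhMe, 80 °C) gives (E)-3-{2-(allyloxy)-5-[(1E)-3-methylbuta-1,3-dien-1-yl]phenyl}prop-2-enal F4.
- Aqueous H2O2 with 10 mol % (R)-2-{bis[3,5-bis(trifluoromethyl)phenyl](trimethylsilyloxy)methyl}pyrrolidine in CH2Cl2 gives the (2R,3S)-epoxy aldehyde F5. The (R)-catalyst is chosen from the standard shielding model.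
- 4-Bromoresorcinol is bis-allylated (allyl bromide, K2CO3) to 2,4-bis(allyloxy)-1-bromobenzene F6.
- Br/Li exchange on F6 (n-BuLi, THF, −78 °C) and addition to F5 give the epoxy carbinol F7. Its carbinol epimers do not matter.
- Buffered Dess–Martin oxidation returns 13.

**Step 5.** Possible failures are regioisomeric arylation at the methyl-substituted end of isoprene, capture of the π-allyl by phenoxide, and diene oligomerisation at 100 °C. The fallback sets out from 8 and comes back at 10. It brings the diene in preformed. Cp2ZrHCl-catalysed syn-hydroboration of 2-methylbut-1-en-3-yne with pinacolborane gives the (E)-3-methylbuta-1,3-dienylboronic acid pinacol ester F8. Suzuki–Miyaura coupling with 8 (Pd(dppf)Cl2, K2CO3, dioxane–H2O, 80 °C) gives 10 with regiochemistry and E-geometry fixed by the boronate.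

## Further compounds
F1 | step 9 | (2R,3R)-3,7-dihydroxy-2-{2-hydroxy-5-[(1E)-3-methylbuta-1,3-dien-1-yl]phenyl}chroman-4-one | C=C(C)/C=C/c1ccc(O)c([C@H]2Oc3cc(O)ccc3C(=O)[C@@H]2O)c1
F2 | step 9 | 3,7,2'-tris(allyl carbonate) of F1 | C=C(C)/C=C/c1ccc(OC(=O)OCC=C)c([C@H]2Oc3cc(OC(=O)OCC=C)ccc3C(=O)[C@@H]2OC(=O)OCC=C)c1
F3 | step 9 | exo cycloadduct of 6 and F2 (two allyl ethers, three allyl carbonates; stereocentres as in 17) | CC1=C[C@@H](c2ccc(OC(=O)OCC=C)c([C@H]3Oc4cc(OC(=O)OCC=C)ccc4C(=O)[C@@H]3OC(=O)OCC=C)c2)[C@H](C(=O)c2ccc3c(c2O)C=CC(C)(C)O3)[C@@H](c2ccc(OCC=C)cc2OCC=C)C1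
F4 | step 8 | (E)-3-{2-(allyloxy)-5-[(1E)-3-methylbuta-1,3-dien-1-yl]phenyl}prop-2-enal | C=CCOc1ccc(/C=C/C(C)=C)cc1/C=C/C=O
F5 | step 8 | (2R,3S)-3-{2-(allyloxy)-5-[(1E)-3-methylbuta-1,3-dien-1-yl]phenyl}oxirane-2-carbaldehyde | O=C[C@@H]1O[C@H]1c1cc(/C=C/C(C)=C)ccc1OCC=C
F6 | step 8 | 2,4-bis(allyloxy)-1-bromobenzene | C=CCOc1ccc(Br)c(OCC=C)c1
F7 | step 8 | [2,4-bis(allyloxy)phenyl]{3-[2-(allyloxy)-5-((1E)-3-methylbuta-1,3-dien-1-yl)phenyl]oxiran-2-yl}methanol, oxirane configured as in 13, carbinol epimers | OC(c1ccc(OCC=C)cc1OCC=C)[C@@H]1O[C@H]1c1cc(/C=C/C(C)=C)ccc1OCC=C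
F8 | step 5 | 4,4,5,5-tetramethyl-2-[(1E)-3-methylbuta-1,3-dien-1-yl]-1,3,2-dioxaborolane | CC(=C)/C=C/B1OC(C)(C)C(C)(C)O1
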